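Slowness set the question for the next run: a flask left for 2.0 h earns its wait if the share s of isomer in isomer plus target is still moving then. The new flask holds twice the charge of the north-east run, and I assumed first-order steps, so that shares carry over; one run cannot test this.

| flask | substrate | remark | time |
|---|---|---|---|
| north-east | 0.016 M | run made earlier |  |
| flask | 0.032 M |  | 2.0 h |

north-east run (percent of the substrate charged)

| time / min | isomer of the product / % | target / % |
|---|---|---|
| 6.00 | 10.4 | 19.3 |
| 12.0 | 18.0 | 20.3 |
| 20.0 | 25.2 | 18.2 |
| 25.0 | 27.5 | 17.6 |
| 30.0 | 29.3 | 16.2 |
| 40.0 | 32.2 | 15.5 |

(standard deviation of a reading: 0.3 percentage points)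

- candidate steps: target <-> isomer of the product; target -> over-reaction product; isomer of the product <-> substrate; substrate <-> target

1. share of isomer of the product in isomer of the product plus target at 30 s
2. share of isomer of the product in isomer of the product plus target at 2.0 h
3. which of isomer of the product and target there is more of at 2.0 h

In the north-east run, at the equally spaced times 20.0 min, 30.0 min and 40.0 min, s read 58.1 %, 64.4 % and 67.5 %. Integrating ds/dt = λ(s∞ − s) makes the gap s∞ − s shrink as exp(−λt), so each equal interval multiplies it by one factor f, here 0.491. Adding the remaining geometric tail to the last share gives the limiting share s∞, the value s is heading for: 70.5 %, an extrapolation rather than a reading, built on differences of shares whose percentages each scatter by 0.3 percentage points.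

The relaxation time τ = 1/λ is 14.1 min. Run backwards, the curve gives 20.7 % at 30 s. Run forwards, it leaves a gap of 0.01 points at 2.0 h. So I decided to charge the flask as planned and put the effort into the sample at 30 s. Since s∞ stands above 0.5, I expected isomer to lead.

The forecast put the shares a little apart from mine, at 18 % (11 % to 25 %) and 74 % (69 % to 81 %), with isomer of the product ahead, and held that "doubling concentration changes nothing".

The flask gave 20.1 % and 71.7 %, with 30.6 % isomer against 12.1 % target; my two shares stood 0.60 points above and 1.2 points below.

    target ⇌ isomer of the product (K = 2.31, k = 4.68 × 10⁻⁴ s⁻¹)
    target → over-reaction product (k = 2.28 × 10⁻⁴ s⁻¹)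
    isomer of the product ⇌ substrate (k = 3.49 × 10⁻⁴ s⁻¹)
    substrate ⇌ target (K = 0.380, k = 0.00132 s⁻¹)

In the flask, the forward half-life of target into isomer, 0.41 h, is shorter than that into over-reaction product, 0.84 h, the way back not counted. The relaxation half-life of isomer and substrate by their step alone, 0.294 h, is short against 2.0 h, and ten times as long makes no difference to the share.

For the neighbour charged with 0.080 M, s∞ again says 70.5 % at 2.0 h, and the curve says 20.7 % at 30 s. That neighbour gives 71.7 % and 20.1 %.

The readings come from a simulation for an exercise; the scatter is artificial.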